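**Plan**

1. The target is read as ent-fisetinidol-(4α→6)-ent-fisetinidol-(4α→8)-catechin-(6→4α)-ent-fisetinidol. Unit A is the terminal unit, unit B carries A at its C6 and is bound through C4 to C8 of catechin (unit C), and unit D sits on C6 of catechin. A, B and D are (2S,3R), 2,3-trans-3,4-cis.
2. Retrosynthesis: in each ent-fisetinidol pyran ring the bonds O1–C2 and C4a–C4 are cut (A first, then B, then D). This gives a resorcinol and an aryl carbinol carrying a trans aryl epoxide; each carbinol C–aryl bond is then cut to an aryllithium and one epoxy aldehyde (4).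
3. Forward: benzylated (+)-catechin is brominated at C8 and iodinated at C6. The iodide gives the C6 arm and, with resorcinol, the pyran ring of D. The bromide gives the C8 arm and, with 4-bromoresorcinol, the pyran ring of B, with bromine left at C6 of B. That bromide gives the last arm and, with resorcinol, the pyran ring of A; hydrogenolysis ends the route.
4. Enabling feature: C4 of unit A is a doubly benzylic methine between C6 of unit B (ortho to the C7 oxygen, para to O1, so its carbinol ionises easily) and C4a of a resorcinol ring whose ortho hydroxyl becomes O1. C2 is benzylic to the catechol ring, so a C2–C3 epoxide is opened 6-endo.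
5. Stereochemistry: unit C is bought as (+)-catechin. C2 and C3 of A, B and D come from one organocatalytic epoxidation (C3 retained, C2 inverted on ring closure), and each C4 is relayed from C3 in the same event.

Key step: step 14

Remark on the chemistry: the carbinol carbon of 11, 17 and 23 forms as a mixture of epimers and is planarised in the next step, so it carries no descriptor in names and SMILES.

**Route**

Step 1
Reactants: 1 3,4-bis(benzyloxy)benzaldehyde; 2 (triphenylphosphoranylidene)acetaldehyde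
Product: 3 (E)-3-[3,4-bis(benzyloxy)phenyl]prop-2-enal
Conditions: 2 (1.1 equiv), toluene, 80 °C
Reagents that add atoms: none
Why: Wittig olefination with the stabilised formyl ylide should give the E-enal selectively.

Step 2
Reactants: 3 (E)-3-[3,4-bis(benzyloxy)phenyl]prop-2-enal
Product: 4 (2S,3R)-3-[3,4-bis(benzyloxy)phenyl]oxirane-2-carbaldehyde (trans)
Conditions: (S)-2-[bis(3,5-bis(trifluoromethyl)phenyl)(trimethylsilyloxy)methyl]pyrrolidine (10 mol%), 35% aq. H2O2 (1.3 equiv), CH2Cl2, rt; quick filtration through Et3N-deactivated silica, used at once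
Reagents that add atoms: hydrogen peroxide, OO
Why: Iminium/enamine-catalysed nucleophilic epoxidation of an enal (Jørgensen-type); the diarylprolinol silyl ether shields one face of the iminium ion and sets both oxirane centres, the (S)-catalyst being the one expected to give the (2S,3R) trans epoxide.

Step 3
Reactants: 5 (+)-catechin
Product: 6 5,7,3′,4′-tetra-O-benzyl-(+)-catechin
Conditions: BnBr (4.4 equiv), K2CO3, DMF, 0 °C → rt
Reagents that add atoms: benzyl bromide, BrCc1ccccc1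
Why: Williamson etherification; K2CO3 deprotonates only the four phenols, so the secondary 3-OH stays free and no stereocentre is touched.

Step 4
Reactants: 6 5,7,3′,4′-tetra-O-benzyl-(+)-catechin
Product: 7 3,5,7,3′,4′-penta-O-benzyl-(+)-catechin
Conditions: NaH, BnBr, n-Bu4NI (cat.), DMF/THF, 0 °C → rt
Reagents that add atoms: benzyl bromide, BrCc1ccccc1
Why: Williamson etherification of the remaining secondary alcohol through its sodium alkoxide.

Step 5
Reactants: 7 3,5,7,3′,4′-penta-O-benzyl-(+)-catechin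
Product: 8 8-bromo-3,5,7,3′,4′-penta-O-benzyl-(+)-catechin
Conditions: NBS (1.0 equiv), CH2Cl2, −78 °C → rt
Reagents that add atoms: N-bromosuccinimide, O=C1CCC(=O)N1Br
Why: Electrophilic aromatic bromination; C8 is the most reactive position of the trioxygenated benzo ring of 3-O-protected benzylated catechin.

Step 6
Reactants: 8 8-bromo-3,5,7,3′,4′-penta-O-benzyl-(+)-catechin
Product: 9 8-bromo-6-iodo-3,5,7,3′,4′-penta-O-benzyl-(+)-catechin
Conditions: NIS (1.2 equiv), CF3CO2H (cat.), CH2Cl2/MeCN, 0 °C → rt, dark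
Reagents that add atoms: N-iodosuccinimide, O=C1CCC(=O)N1I
Why: Electrophilic aromatic iodination at C6, the only open position of the trioxygenated ring, which is far more activated than the catechol dibenzyl ether ring.

Step 7
Reactants: 9 8-bromo-6-iodo-3,5,7,3′,4′-penta-O-benzyl-(+)-catechin; 4 (2S,3R)-3-[3,4-bis(benzyloxy)phenyl]oxirane-2-carbaldehyde
Product: 11 8-bromo-penta-O-benzylcatechin carrying at C6 the group CH(OH)[(2R,3R)-3-(3,4-bis(benzyloxy)phenyl)oxiran-2-yl] (carbinol epimers), via 8-bromo-6-lithio-penta-O-benzylcatechin 10 (not isolated)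
Conditions: n-BuLi (1.05 equiv), THF, −78 °C, 10 min; then 4 (1.3 equiv), −78 → −40 °C; sat. aq. NH4Cl at −78 °C
Reagents that add atoms: none
Why: Halogen–lithium exchange is much faster at iodine than at bromine at −78 °C, and the aryllithium adds 1,2 to the aldehyde faster than it opens the epoxide.

Step 8
Reactants: 11 C6 epoxy carbinol of 8-bromo-penta-O-benzylcatechin; 12 resorcinol
Product: 14 8-bromo dimer ent-fisetinidol-(4α→6)-catechin, unit C penta-O-benzyl, unit D (2S,3R,4S) 3′,4′-di-O-benzyl with free 3-OH and 7-OH, via Friedel–Crafts adduct 13 (not isolated)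
Conditions: 12 (5 equiv), camphor-10-sulfonic acid (0.2 equiv), 4 Å MS, CH2Cl2/MeCN (9:1), −40 → 0 °C
Reagents that add atoms: none
Why: Proposed new method: acid ionises the carbinol to a benzylic cation stabilised by the two ortho benzyloxy groups and the para ring oxygen, resorcinol adds through C4 to the face flanked by the oxirane oxygen (C3–H in the cation plane, hydrogen bond from its phenolic OH; this sets C4 of unit D cis to the C3 oxygen), and its ortho hydroxyl then opens the epoxide 6-endo at the benzylic C2 with inversion (C3 retained, 2,3-trans); the closest known reaction types are the acid-catalysed annulation of phenols with 1,3-diarylallyl alcohols to 2,4-diarylchromans and the 6-endo opening of aryl epoxides by hydroxyl groups.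

Step 9
Reactants: 14 8-bromo dimer with free 3-OH and 7-OH on unit D
Product: 15 8-bromo dimer, nona-O-benzyl (unit D 3-O- and 7-O-benzylated)
Conditions: NaH (3 equiv), BnBr (3 equiv), n-Bu4NI (cat.), DMF, 0 °C → rt
Reagents that add atoms: benzyl bromide, BrCc1ccccc1
Why: Williamson etherification of the phenol and the secondary alcohol; the aryl bromide and all stereocentres are inert to NaH.

Step 10
Reactants: 15 nona-O-benzyl 8-bromo dimer; 4 (2S,3R)-3-[3,4-bis(benzyloxy)phenyl]oxirane-2-carbaldehyde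
Product: 17 nona-O-benzyl dimer carrying at C8 of unit C the group CH(OH)[(2R,3R)-3-(3,4-bis(benzyloxy)phenyl)oxiran-2-yl] (carbinol epimers), via 8-lithio dimer 16 (not isolated)
Conditions: n-BuLi (1.1 equiv), THF, −78 °C; then 4 (1.5 equiv), −78 → −40 °C; sat. aq. NH4Cl at −78 °C
Reagents that add atoms: none
Why: Bromine–lithium exchange followed by 1,2-addition of the aryllithium to the aldehyde, as for 8-lithiated benzylated catechins; benzyl ethers and the epoxide are stable at −78 °C.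

Step 11
Reactants: 17 C8 epoxy carbinol of the nona-O-benzyl dimer; 18 4-bromoresorcinol
Product: 20 trimer [6-bromo-ent-fisetinidol]-(4α→8)-catechin-(6→4α)-ent-fisetinidol, units C and D benzylated as in 15, unit B (2S,3R,4S) 3′,4′-di-O-benzyl with free 3-OH and 7-OH, via Friedel–Crafts adduct 19 (not isolated)
Conditions: 18 (5 equiv), camphor-10-sulfonic acid (0.2 equiv), 4 Å MS, CH2Cl2/MeCN (9:1), −40 → 0 °C
Reagents that add atoms: none
Why: Proposed new method: the same cationic Friedel–Crafts alkylation/6-endo epoxide opening as in step 8, the cation now being stabilised by the C7 benzyloxy group, O1 and the C5 benzyloxy group of unit C; 4-bromoresorcinol can react only through C6 (para to one OH, ortho to the other), so the bromine ends at C6 of unit B, C4 is set cis to the C3 oxygen by attack on the oxirane-oxygen face and C2 by inversion; closest known reaction types as in step 8.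

Step 12
Reactants: 20 bromo trimer with free 3-OH and 7-OH on unit B
Product: 21 bromo trimer, trideca-O-benzyl (unit B 3-O- and 7-O-benzylated)
Conditions: NaH (3 equiv), BnBr (3 equiv), n-Bu4NI (cat.), DMF, 0 °C → rt
Reagents that add atoms: benzyl bromide, BrCc1ccccc1
Why: Williamson etherification, as in step 9.

Step 13
Reactants: 21 trideca-O-benzyl bromo trimer; 4 (2S,3R)-3-[3,4-bis(benzyloxy)phenyl]oxirane-2-carbaldehyde
Product: 23 trideca-O-benzyl trimer carrying at C6 of unit B the group CH(OH)[(2R,3R)-3-(3,4-bis(benzyloxy)phenyl)oxiran-2-yl] (carbinol epimers), via 6-lithio trimer 22 (not isolated)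
Conditions: n-BuLi (1.1 equiv), THF, −78 °C; then 4 (1.5 equiv), −78 → −40 °C; sat. aq. NH4Cl at −78 °C
Reagents that add atoms: none
Why: Bromine–lithium exchange and 1,2-addition to the aldehyde, as in step 10; the only halogen in 21 is the one at C6 of unit B.

Step 14
Reactants: 23 C6 epoxy carbinol of the trideca-O-benzyl trimer; 12 resorcinol
Product: 25 protected tetramer, pentadeca-O-benzyl, unit A (2S,3R,4S) 3′,4′-di-O-benzyl with free 3-OH and 7-OH, via Friedel–Crafts adduct 24 (not isolated)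
Conditions: 12 (5 equiv), camphor-10-sulfonic acid (0.2 equiv), 4 Å MS, CH2Cl2/MeCN (9:1), −40 → 0 °C
Reagents that add atoms: none
Why: Proposed new method: the acid ionises the secondary carbinol of 23 to a benzylic cation at the future C4 of unit A, stabilised by the ortho benzyloxy group at C7 and the para ring oxygen O1 of unit B; resorcinol captures it through its C4 (Friedel–Crafts alkylation, 24), and the hydroxyl ortho to the new bond then opens the acid-activated epoxide at the benzylic carbon C2, so that C4a–C4 and O1–C2 form in one pot. The closest known reaction types are the acid-catalysed [3+3] annulation of phenols with 1,3-diarylallyl alcohols to 2,4-diarylchromans (Friedel–Crafts alkylation, then hydroalkoxylation) and the acid-catalysed 6-endo opening of aryl epoxides by a hydroxyl group; the new element is an epoxide in place of the alkene, which supplies the 3-hydroxyl. The pyran ring closes 6-endo-tet at C2, favoured over 5-exo at C3 because C2 is benzylic to the 3,4-bis(benzyloxy)phenyl ring. C3 keeps its C–O bond and so its configuration from 4; C2 is inverted by backside attack (2,3-trans, the same outcome that any SN1 component would favour); C4 is set by 1,2-induction from C3, because in the cation the C3–H bond lies in the cation plane (allylic strain with the aryl ring) and the resorcinol carbon should add to the face flanked by the oxirane oxygen, guided by a hydrogen bond from its phenolic OH and kept off the other face by C2–H (compare glycosylations of 2,3-anhydrofuranosyl donors, where the new bond forms cis to the oxirane oxygen), and this face gives the 3,4-cis (4S) relation after ring closure. The step needs ionisation of the carbinol before the epoxide (the 2,4-dioxygenated ring at C4 is more electron-rich than the 3,4-dioxygenated ring at C2; low temperature), C- rather than O-alkylation of resorcinol (usual for stabilised benzylic cations) and capture by free resorcinol ahead of the benzylated arenes of 23 (excess of 12).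

Step 15
Reactants: 25 pentadeca-O-benzyl tetramer
Product: 26 ent-fisetinidol-(4α→6)-ent-fisetinidol-(4α→8)-catechin-(6→4α)-ent-fisetinidol (target)
Conditions: H2 (1 atm), Pd(OH)2/C, THF/MeOH/H2O, rt
Reagents that add atoms: none
Why: Hydrogenolysis of the fifteen benzyl ethers under neutral conditions, as used for benzylated proanthocyanidin oligomers; the pyran C2–O1 bonds, the C4–aryl bonds and all stereocentres should be left untouched.

**Compound list**

1 | 3,4-bis(benzyloxy)benzaldehyde | O=Cc1ccc(OCc2ccccc2)c(OCc2ccccc2)c1 | starting material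
2 | (triphenylphosphoranylidene)acetaldehyde | O=CC=P(c1ccccc1)(c1ccccc1)c1ccccc1 | starting material
3 | (E)-3-[3,4-bis(benzyloxy)phenyl]prop-2-enal | O=C/C=C/c1ccc(OCc2ccccc2)c(OCc2ccccc2)c1 | intermediate
4 | (2S,3R)-3-[3,4-bis(benzyloxy)phenyl]oxirane-2-carbaldehyde | O=C[C@H]1O[C@@H]1c1ccc(OCc2ccccc2)c(OCc2ccccc2)c1 | intermediate
5 | (+)-catechin, (2R,3S) | Oc1cc(O)c2c(c1)O[C@H](c1ccc(O)c(O)c1)[C@@H](O)C2 | starting material
6 | 5,7,3′,4′-tetra-O-benzyl-(+)-catechin | c1c(OCc4ccccc4)cc(OCc4ccccc4)c2c1O[C@H](c1ccc(OCc4ccccc4)c(OCc4ccccc4)c1)[C@@H](O)C2 | intermediate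
7 | 3,5,7,3′,4′-penta-O-benzyl-(+)-catechin | c1c(OCc4ccccc4)cc(OCc4ccccc4)c2c1O[C@H](c1ccc(OCc4ccccc4)c(OCc4ccccc4)c1)[C@@H](OCc4ccccc4)C2 | intermediate
8 | 8-bromo-penta-O-benzylcatechin | Brc1c(OCc4ccccc4)cc(OCc4ccccc4)c2c1O[C@H](c1ccc(OCc4ccccc4)c(OCc4ccccc4)c1)[C@@H](OCc4ccccc4)C2 | intermediate
9 | 8-bromo-6-iodo-penta-O-benzylcatechin | Brc1c(OCc4ccccc4)c(I)c(OCc4ccccc4)c2c1O[C@H](c1ccc(OCc4ccccc4)c(OCc4ccccc4)c1)[C@@H](OCc4ccccc4)C2 | intermediate
10 | 8-bromo-6-lithio-penta-O-benzylcatechin | Brc1c(OCc4ccccc4)c([Li])c(OCc4ccccc4)c2c1O[C@H](c1ccc(OCc4ccccc4)c(OCc4ccccc4)c1)[C@@H](OCc4ccccc4)C2 | intermediate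
11 | C6 epoxy carbinol of 8-bromo-penta-O-benzylcatechin (carbinol epimers) | Brc1c(OCc4ccccc4)c(C(O)[C@H]5O[C@@H]5c5ccc(OCc4ccccc4)c(OCc4ccccc4)c5)c(OCc4ccccc4)c2c1O[C@H](c1ccc(OCc4ccccc4)c(OCc4ccccc4)c1)[C@@H](OCc4ccccc4)C2 | intermediate
12 | resorcinol | Oc1cccc(O)c1 | starting material
13 | Friedel–Crafts adduct of 11 with resorcinol (2,4-dihydroxyphenyl at the former carbinol carbon, epoxide intact) | Brc1c(OCc4ccccc4)c([C@H](c3ccc(O)cc3O)[C@H]5O[C@@H]5c5ccc(OCc4ccccc4)c(OCc4ccccc4)c5)c(OCc4ccccc4)c2c1O[C@H](c1ccc(OCc4ccccc4)c(OCc4ccccc4)c1)[C@@H](OCc4ccccc4)C2 | intermediate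
14 | 8-bromo dimer, unit D (2S,3R,4S) with free 3-OH and 7-OH | Brc1c(OCc4ccccc4)c([C@@H]2c3ccc(O)cc3O[C@@H](c3ccc(OCc4ccccc4)c(OCc4ccccc4)c3)[C@@H]2O)c(OCc4ccccc4)c2c1O[C@H](c1ccc(OCc4ccccc4)c(OCc4ccccc4)c1)[C@@H](OCc4ccccc4)C2 | intermediate
15 | 8-bromo dimer, nona-O-benzyl | Brc1c(OCc4ccccc4)c([C@@H]2c3ccc(OCc4ccccc4)cc3O[C@@H](c3ccc(OCc4ccccc4)c(OCc4ccccc4)c3)[C@@H]2OCc4ccccc4)c(OCc4ccccc4)c2c1O[C@H](c1ccc(OCc4ccccc4)c(OCc4ccccc4)c1)[C@@H](OCc4ccccc4)C2 | intermediate
16 | 8-lithio dimer, nona-O-benzyl | [Li]c1c(OCc4ccccc4)c([C@@H]2c3ccc(OCc4ccccc4)cc3O[C@@H](c3ccc(OCc4ccccc4)c(OCc4ccccc4)c3)[C@@H]2OCc4ccccc4)c(OCc4ccccc4)c2c1O[C@H](c1ccc(OCc4ccccc4)c(OCc4ccccc4)c1)[C@@H](OCc4ccccc4)C2 | intermediate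
17 | C8 epoxy carbinol of the nona-O-benzyl dimer (carbinol epimers) | OC([C@H]5O[C@@H]5c5ccc(OCc4ccccc4)c(OCc4ccccc4)c5)c1c(OCc4ccccc4)c([C@@H]2c3ccc(OCc4ccccc4)cc3O[C@@H](c3ccc(OCc4ccccc4)c(OCc4ccccc4)c3)[C@@H]2OCc4ccccc4)c(OCc4ccccc4)c2c1O[C@H](c1ccc(OCc4ccccc4)c(OCc4ccccc4)c1)[C@@H](OCc4ccccc4)C2 | intermediate
18 | 4-bromoresorcinol (4-bromobenzene-1,3-diol) | Oc1ccc(Br)c(O)c1 | starting material
19 | Friedel–Crafts adduct of 17 with 4-bromoresorcinol (5-bromo-2,4-dihydroxyphenyl at the former carbinol carbon, epoxide intact) | Oc1cc(O)c(Br)cc1[C@H]([C@H]5O[C@@H]5c5ccc(OCc4ccccc4)c(OCc4ccccc4)c5)c1c(OCc4ccccc4)c([C@@H]2c3ccc(OCc4ccccc4)cc3O[C@@H](c3ccc(OCc4ccccc4)c(OCc4ccccc4)c3)[C@@H]2OCc4ccccc4)c(OCc4ccccc4)c2c1O[C@H](c1ccc(OCc4ccccc4)c(OCc4ccccc4)c1)[C@@H](OCc4ccccc4)C2 | intermediate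
20 | bromo trimer, unit B (2S,3R,4S) 6-bromo with free 3-OH and 7-OH | Brc1cc2c(cc1O)O[C@@H](c1ccc(OCc4ccccc4)c(OCc4ccccc4)c1)[C@H](O)[C@@H]2c1c(OCc4ccccc4)c([C@@H]2c3ccc(OCc4ccccc4)cc3O[C@@H](c3ccc(OCc4ccccc4)c(OCc4ccccc4)c3)[C@@H]2OCc4ccccc4)c(OCc4ccccc4)c2c1O[C@H](c1ccc(OCc4ccccc4)c(OCc4ccccc4)c1)[C@@H](OCc4ccccc4)C2 | intermediate
21 | bromo trimer, trideca-O-benzyl | Brc1cc2c(cc1OCc4ccccc4)O[C@@H](c1ccc(OCc4ccccc4)c(OCc4ccccc4)c1)[C@H](OCc4ccccc4)[C@@H]2c1c(OCc4ccccc4)c([C@@H]2c3ccc(OCc4ccccc4)cc3O[C@@H](c3ccc(OCc4ccccc4)c(OCc4ccccc4)c3)[C@@H]2OCc4ccccc4)c(OCc4ccccc4)c2c1O[C@H](c1ccc(OCc4ccccc4)c(OCc4ccccc4)c1)[C@@H](OCc4ccccc4)C2 | intermediate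
22 | 6-lithio trimer (lithium at C6 of unit B), trideca-O-benzyl | [Li]c1cc2c(cc1OCc4ccccc4)O[C@@H](c1ccc(OCc4ccccc4)c(OCc4ccccc4)c1)[C@H](OCc4ccccc4)[C@@H]2c1c(OCc4ccccc4)c([C@@H]2c3ccc(OCc4ccccc4)cc3O[C@@H](c3ccc(OCc4ccccc4)c(OCc4ccccc4)c3)[C@@H]2OCc4ccccc4)c(OCc4ccccc4)c2c1O[C@H](c1ccc(OCc4ccccc4)c(OCc4ccccc4)c1)[C@@H](OCc4ccccc4)C2 | intermediate
23 | epoxy carbinol at C6 of unit B of the trideca-O-benzyl trimer (carbinol epimers) | OC([C@H]5O[C@@H]5c5ccc(OCc4ccccc4)c(OCc4ccccc4)c5)c1cc2c(cc1OCc4ccccc4)O[C@@H](c1ccc(OCc4ccccc4)c(OCc4ccccc4)c1)[C@H](OCc4ccccc4)[C@@H]2c1c(OCc4ccccc4)c([C@@H]2c3ccc(OCc4ccccc4)cc3O[C@@H](c3ccc(OCc4ccccc4)c(OCc4ccccc4)c3)[C@@H]2OCc4ccccc4)c(OCc4ccccc4)c2c1O[C@H](c1ccc(OCc4ccccc4)c(OCc4ccccc4)c1)[C@@H](OCc4ccccc4)C2 | intermediate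
24 | Friedel–Crafts adduct of 23 with resorcinol (2,4-dihydroxyphenyl at the former carbinol carbon, epoxide intact) | Oc1cc(O)ccc1[C@H]([C@H]5O[C@@H]5c5ccc(OCc4ccccc4)c(OCc4ccccc4)c5)c1cc2c(cc1OCc4ccccc4)O[C@@H](c1ccc(OCc4ccccc4)c(OCc4ccccc4)c1)[C@H](OCc4ccccc4)[C@@H]2c1c(OCc4ccccc4)c([C@@H]2c3ccc(OCc4ccccc4)cc3O[C@@H](c3ccc(OCc4ccccc4)c(OCc4ccccc4)c3)[C@@H]2OCc4ccccc4)c(OCc4ccccc4)c2c1O[C@H](c1ccc(OCc4ccccc4)c(OCc4ccccc4)c1)[C@@H](OCc4ccccc4)C2 | intermediate
25 | pentadeca-O-benzyl tetramer, unit A (2S,3R,4S) with free 3-OH and 7-OH | Oc1ccc2c(c1)O[C@@H](c1ccc(OCc4ccccc4)c(OCc4ccccc4)c1)[C@H](O)[C@@H]2c1cc2c(cc1OCc4ccccc4)O[C@@H](c1ccc(OCc4ccccc4)c(OCc4ccccc4)c1)[C@H](OCc4ccccc4)[C@@H]2c1c(OCc4ccccc4)c([C@@H]2c3ccc(OCc4ccccc4)cc3O[C@@H](c3ccc(OCc4ccccc4)c(OCc4ccccc4)c3)[C@@H]2OCc4ccccc4)c(OCc4ccccc4)c2c1O[C@H](c1ccc(OCc4ccccc4)c(OCc4ccccc4)c1)[C@@H](OCc4ccccc4)C2 | intermediate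
26 | ent-fisetinidol-(4α→6)-ent-fisetinidol-(4α→8)-catechin-(6→4α)-ent-fisetinidol | Oc1ccc2c(c1)O[C@@H](c1ccc(O)c(O)c1)[C@H](O)[C@@H]2c1cc2c(cc1O)O[C@@H](c1ccc(O)c(O)c1)[C@H](O)[C@@H]2c1c(O)c([C@@H]2c3ccc(O)cc3O[C@@H](c3ccc(O)c(O)c3)[C@@H]2O)c(O)c2c1O[C@H](c1ccc(O)c(O)c1)[C@@H](O)C2 | target

**Totals**

Total step count: 15. Longest linear sequence: 13 steps (steps 3 to 15, from catechin 5); steps 1 and 2 supply aldehyde 4, which enters at steps 7, 10 and 13.

**Steps most likely to fail**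

Step 14. The risk is that the resorcinol carbon adds to the other face of the C4 cation, or to both faces, so that unit A forms with the 3,4-trans relation. The fallback sets out from 23 and comes back at 25, and lets arene and hydride change roles through known reactions. 4-Bromoresorcinol 18 is converted (MOMCl, i-Pr2NEt, CH2Cl2) into 1-bromo-2,4-bis(methoxymethoxy)benzene F1. Carbinol 23 is oxidised with Dess–Martin periodinane (NaHCO3, CH2Cl2) to the aryl epoxy ketone F2. Bromine–lithium exchange on F1 (n-BuLi, THF, −78 °C) and addition to F2 should give the tertiary epoxy carbinol F3. CF3CO2H/Et3SiH (CH2Cl2, −40 → 0 °C) should then reduce the doubly benzylic carbinol (ionic hydrogenation), cleave the methoxymethyl ethers and let the freed phenol open the epoxide 6-endo, giving 25. Because the hydride now enters where the arene entered before, the face preference that spoiled step 14 leads here to the wanted C4 epimer.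

Step 11. The risk is slow capture of the crowded cation at the C8 arm by the less nucleophilic 4-bromoresorcinol, so that the cation or the epoxide is lost to rearrangement or to attack by a neighbouring benzyloxy oxygen. The fallback sets out from 15 and 4 and comes back at 20; it is the classical acid-mediated condensation of a flavan-3,4-diol with a phloroglucinol-type nucleophile. Commercial 4,6-dibromoresorcinol is protected (MOMCl, i-Pr2NEt) as 1,5-dibromo-2,4-bis(methoxymethoxy)benzene F4. Mono bromine–lithium exchange (n-BuLi, 1.0 equiv, THF, −78 °C) and addition to 4 should give the epoxy carbinol F5. Dilute aqueous HCl in THF should remove the methoxymethyl groups and close the pyran ring by 6-endo epoxide opening, giving (2S,3R)-2-[3,4-bis(benzyloxy)phenyl]-6-bromochromane-3,4,7-triol F6. Dimer 15 is debrominated (n-BuLi, THF, −78 °C; then MeOH) to the nona-O-benzyl dimer F7, whose only phloroglucinol-type position is C8 of unit C. Condensation of F6 with F7 (BF3·OEt2, CH2Cl2, −20 → 0 °C) should give 20. Both C4 epimers are to be expected from this route, the wanted 3,4-cis one probably as the lesser, so 20 would be obtained after chromatography.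

Step 8. The risk is that the acid opens the electron-rich aryl epoxide before, or instead of, ionising the carbinol, which would lead to rearrangement to a ketone or to arylation at C2. The fallback sets out from 8 and 4 and comes back at 14, again by flavan-3,4-diol condensation. Bromine–lithium exchange on 1-bromo-2,4-bis(methoxymethoxy)benzene F1 (n-BuLi, THF, −78 °C) and addition to 4 should give the epoxy carbinol F8. Dilute aqueous HCl in THF should convert it into (2S,3R)-2-[3,4-bis(benzyloxy)phenyl]chromane-3,4,7-triol F9. Condensation of F9 with an excess of 8 (BF3·OEt2, CH2Cl2, −20 → 0 °C) can occur only at C6, since C8 is blocked by bromine, and should give 14 together with its C4 epimer, to be separated by chromatography.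

**Further compounds**

F1 | step 14 | 1-bromo-2,4-bis(methoxymethoxy)benzene | COCOc1ccc(Br)c(OCOC)c1
F2 | step 14 | aryl epoxy ketone from 23: [(2S,3R)-3-(3,4-bis(benzyloxy)phenyl)oxiran-2-yl] ketone at C6 of unit B of the trideca-O-benzyl trimer | O=C([C@H]5O[C@@H]5c5ccc(OCc4ccccc4)c(OCc4ccccc4)c5)c1cc2c(cc1OCc4ccccc4)O[C@@H](c1ccc(OCc4ccccc4)c(OCc4ccccc4)c1)[C@H](OCc4ccccc4)[C@@H]2c1c(OCc4ccccc4)c([C@@H]2c3ccc(OCc4ccccc4)cc3O[C@@H](c3ccc(OCc4ccccc4)c(OCc4ccccc4)c3)[C@@H]2OCc4ccccc4)c(OCc4ccccc4)c2c1O[C@H](c1ccc(OCc4ccccc4)c(OCc4ccccc4)c1)[C@@H](OCc4ccccc4)C2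
F3 | step 14 | tertiary carbinol from F2 carrying a 2,4-bis(methoxymethoxy)phenyl group at the carbinol carbon (carbinol epimers) | OC(c1ccc(OCOC)cc1OCOC)([C@H]5O[C@@H]5c5ccc(OCc4ccccc4)c(OCc4ccccc4)c5)c1cc2c(cc1OCc4ccccc4)O[C@@H](c1ccc(OCc4ccccc4)c(OCc4ccccc4)c1)[C@H](OCc4ccccc4)[C@@H]2c1c(OCc4ccccc4)c([C@@H]2c3ccc(OCc4ccccc4)cc3O[C@@H](c3ccc(OCc4ccccc4)c(OCc4ccccc4)c3)[C@@H]2OCc4ccccc4)c(OCc4ccccc4)c2c1O[C@H](c1ccc(OCc4ccccc4)c(OCc4ccccc4)c1)[C@@H](OCc4ccccc4)C2
F4 | step 11 | 1,5-dibromo-2,4-bis(methoxymethoxy)benzene | COCOc1cc(OCOC)c(Br)cc1Br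
F5 | step 11 | [5-bromo-2,4-bis(methoxymethoxy)phenyl][(2R,3R)-3-(3,4-bis(benzyloxy)phenyl)oxiran-2-yl]methanol (carbinol epimers) | COCOc1cc(OCOC)c(C(O)[C@H]2O[C@@H]2c2ccc(OCc3ccccc3)c(OCc3ccccc3)c2)cc1Br
F6 | step 11 | (2S,3R)-2-[3,4-bis(benzyloxy)phenyl]-6-bromochromane-3,4,7-triol (C4 epimers) | Brc1cc2c(cc1O)O[C@@H](c1ccc(OCc3ccccc3)c(OCc3ccccc3)c1)[C@H](O)C2O
F7 | step 11 | debrominated nona-O-benzyl dimer (hydrogen at C8 of unit C) | c1c(OCc4ccccc4)c([C@@H]2c3ccc(OCc4ccccc4)cc3O[C@@H](c3ccc(OCc4ccccc4)c(OCc4ccccc4)c3)[C@@H]2OCc4ccccc4)c(OCc4ccccc4)c2c1O[C@H](c1ccc(OCc4ccccc4)c(OCc4ccccc4)c1)[C@@H](OCc4ccccc4)C2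
F8 | step 8 | [2,4-bis(methoxymethoxy)phenyl][(2R,3R)-3-(3,4-bis(benzyloxy)phenyl)oxiran-2-yl]methanol (carbinol epimers) | COCOc1ccc(C(O)[C@H]2O[C@@H]2c2ccc(OCc3ccccc3)c(OCc3ccccc3)c2)c(OCOC)c1
F9 | step 8 | (2S,3R)-2-[3,4-bis(benzyloxy)phenyl]chromane-3,4,7-triol (C4 epimers) | Oc1ccc2c(c1)O[C@@H](c1ccc(OCc3ccccc3)c(OCc3ccccc3)c1)[C@H](O)C2O
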